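**Plan**

- Labels: ring A = the acylated ring (C1' acyl, C2' OH, C3' carrying C7, C4' OH, C5' H, C6' OMe); ring B = enone aryl; ring C = aryl on C7; ring D = aryl on C1; C1–C7 = heptene chain counted from the CH2 on ring D.
- Retrosynthetic cuts, in order: C1'–C(=O) (aryl iodide plus cinnamic Weinreb amide); ring A itself at C1'–C2', C2'–C3' and C4'–C5'; C5=C6 (cross-metathesis); C7–C(alkyne) (allylic alkynylation).
- Enabling feature: without its acyl group ring A is a 5-methoxyresorcinol with C7 on the carbon between the two oxygens (O on C2' and C4', OMe on C6' para to C3'). The ynol ether unit C7–C≡C–OSi and the ketene CH2=C(OMe)–CH=C=O assemble exactly this pattern.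
- Forward order: ring C phosphate to the (S)-enyne; ring D aldehyde to the (R)-homoallyl ether; metathesis joins C1–C7; the alkyne becomes a siloxyalkyne; benzannulation closes ring A (the only ring made); iodination and acylation add the ring B enone; two deprotections.
- Stereochemistry: C7 from copper/chiral carbene SN2' alkynylation; C3 from allylboration with the (+)-α-pinene-derived borane; C5=C6 (E) from metathesis; the enone (E) from the cinnamate.

Key step: step 13

Remarks before the steps: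
- Hep = (1S,2E,5R)-5-(tert-butyldimethylsilyloxy)-1,7-bis[4-(triisopropylsilyloxy)phenyl]hept-2-en-1-yl; its C1 is C7 of the target.
- Assumption: the sense of induction of the chiral carbene–copper catalyst in step 4 is taken to follow its behaviour with other (E)-aryl allylic phosphates; the ligand antipode meant throughout is the one that delivers the (S)-enyne.
- The descriptor at C7 reads R in the terminal alkyne of step 10 only because the alkyne loses CIP rank there; the spatial arrangement is unchanged.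

**Route**

Step 1
Reactants: 1 methyl (E)-3-(4-hydroxyphenyl)prop-2-enoate
Product: 2 methyl (E)-3-[4-(triisopropylsilyloxy)phenyl]prop-2-enoate
Conditions: TIPSCl, imidazole, DMF, 0 °C → rt
Reagents that add atoms: triisopropylsilyl chloride, CC(C)[Si](Cl)(C(C)C)C(C)C
Why: Imidazole-promoted O-silylation of the phenol should give an aryl TIPS ether that tolerates hydride, organometallic and dilute-acid steps and is removed by fluoride at the end.

Step 2
Reactants: 2 methyl (E)-3-[4-(triisopropylsilyloxy)phenyl]prop-2-enoate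
Product: 3 (E)-3-[4-(triisopropylsilyloxy)phenyl]prop-2-en-1-ol
Conditions: i-Bu2AlH (2.2 equiv), CH2Cl2, −78 → 0 °C
Reagents that add atoms: none
Why: 1,2-Reduction of the enoate by the aluminium hydride at low temperature should give the allylic alcohol without touching the alkene or the silyl ether.

Step 3
Reactants: 3 (E)-3-[4-(triisopropylsilyloxy)phenyl]prop-2-en-1-ol
Product: 4 diethyl (E)-3-[4-(triisopropylsilyloxy)phenyl]prop-2-en-1-yl phosphate
Conditions: ClP(O)(OEt)2, Et3N, DMAP (cat.), CH2Cl2, 0 °C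
Reagents that add atoms: diethyl chlorophosphate, CCOP(=O)(Cl)OCC
Why: O-Phosphorylation of the primary allylic alcohol installs the leaving group used in copper-catalysed SN2' substitution.

Step 4
Reactants: 4 diethyl (E)-3-[4-(triisopropylsilyloxy)phenyl]prop-2-en-1-yl phosphate; 5 ethynyltrimethylsilane
Product: 7 (S)-trimethyl{3-[4-(triisopropylsilyloxy)phenyl]pent-4-en-1-yn-1-yl}silane, via alkynylalane 6 (not isolated)
Conditions: 5, i-Bu2AlH, Et3N (5 mol %), hexane, 0 → 55 °C; then 4, CuCl2·2H2O (2 mol %), chiral sulfonate-bearing imidazolinium salt (carbene precursor, 2.5 mol %), THF, −30 °C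
Reagents that add atoms: none
Why: Copper-catalysed enantioselective allylic substitution with an alkynylaluminium reagent should go γ-selectively (SN2') at the aryl-bearing carbon, with the chiral carbene on copper choosing the alkene face and so setting C7, while the Lewis-acidic, base-free medium should keep the skipped enyne from isomerising.

Step 5
Reactants: 8 3-(4-hydroxyphenyl)propan-1-ol
Product: 9 3-[4-(triisopropylsilyloxy)phenyl]propan-1-ol
Conditions: NaH (1.0 equiv), THF, 0 °C; TIPSCl, 0 °C → rt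
Reagents that add atoms: triisopropylsilyl chloride, CC(C)[Si](Cl)(C(C)C)C(C)C
Why: One equivalent of base deprotonates only the far more acidic phenol, so silylation of the phenoxide should leave the primary alcohol free.

Step 6
Reactants: 9 3-[4-(triisopropylsilyloxy)phenyl]propan-1-ol
Product: 10 3-[4-(triisopropylsilyloxy)phenyl]propanal
Conditions: TEMPO (10 mol %), PhI(OAc)2, CH2Cl2, rt
Reagents that add atoms: none
Why: Oxoammonium-mediated oxidation of the primary alcohol stops cleanly at the aldehyde under near-neutral conditions.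

Step 7
Reactants: 10 3-[4-(triisopropylsilyloxy)phenyl]propanal
Product: 12 (R)-1-[4-(triisopropylsilyloxy)phenyl]hex-5-en-3-ol, via borinate 11 (not isolated)
Conditions: (−)-Ipc2B(allyl), Et2O, −78 °C; then NaOH, H2O2, 0 °C → rt
Reagents that add atoms: (−)-B-allyldiisopinocampheylborane, C=CCB([C@@H]1C[C@@H]2C[C@H]([C@H]1C)C2(C)C)[C@@H]1C[C@@H]2C[C@H]([C@H]1C)C2(C)C
Why: Brown allylboration through a closed chair transition state, in which the isopinocampheyl groups derived from (+)-α-pinene send the allyl group to the Si face of the unbranched aldehyde, should set the carbinol centre as R.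

Step 8
Reactants: 12 (R)-1-[4-(triisopropylsilyloxy)phenyl]hex-5-en-3-ol
Product: 13 (R)-tert-butyldimethyl({1-[4-(triisopropylsilyloxy)phenyl]hex-5-en-3-yl}oxy)silane
Conditions: TBSCl, imidazole, DMF, rt
Reagents that add atoms: tert-butyldimethylsilyl chloride, CC(C)(C)[Si](C)(C)Cl
Why: Standard silylation of the secondary alcohol gives an ether that survives organolithium, peroxide and thermal steps and is later removed by dilute acid while aryl TIPS ethers stay.

Step 9
Reactants: 7 (S)-trimethyl{3-[4-(triisopropylsilyloxy)phenyl]pent-4-en-1-yn-1-yl}silane; 13 (R)-tert-butyldimethyl({1-[4-(triisopropylsilyloxy)phenyl]hex-5-en-3-yl}oxy)silane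
Product: 14 (3S,4E,7R)-7-(tert-butyldimethylsilyloxy)-3,9-bis[4-(triisopropylsilyloxy)phenyl]-1-(trimethylsilyl)non-4-en-1-yne
Conditions: second-generation Hoveyda–Grubbs catalyst (5 mol %), 13 (2.5 equiv), 1,4-benzoquinone (10 mol %), CH2Cl2, 40 °C
Reagents that add atoms: none
Why: Olefin cross-metathesis between a fast-reacting homoallyl ether and a slowly dimerising, allylically branched alkene should give the E-alkene selectively, the C-silyl cap keeping the alkyne out of enyne metathesis and the quinone suppressing double-bond migration.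

Step 10
Reactants: 14 (3S,4E,7R)-7-(tert-butyldimethylsilyloxy)-3,9-bis[4-(triisopropylsilyloxy)phenyl]-1-(trimethylsilyl)non-4-en-1-yne
Product: 15 (3R,4E,7R)-7-(tert-butyldimethylsilyloxy)-3,9-bis[4-(triisopropylsilyloxy)phenyl]non-4-en-1-yne
Conditions: AgNO3 (20 mol %), acetone–H2O, rt
Reagents that add atoms: none
Why: Silver-catalysed protodesilylation cleaves only the C(sp)–Si bond under neutral conditions, sparing the O-silyl ethers and keeping base away from the acidic C3–H.

Step 11
Reactants: 15 (3R,4E,7R)-7-(tert-butyldimethylsilyloxy)-3,9-bis[4-(triisopropylsilyloxy)phenyl]non-4-en-1-yne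
Product: 18 triisopropylsilyl (3S,4E,7R)-7-(tert-butyldimethylsilyloxy)-3,9-bis[4-(triisopropylsilyloxy)phenyl]non-4-en-1-yn-1-yl ether, via lithium acetylide 16 (not isolated), via lithium ynolate 17 (not isolated)
Conditions: n-BuLi (1.0 equiv), THF, −78 °C; LiOOt-Bu (from t-BuOOH and LiN(SiMe3)2), −78 → 0 °C; TIPSOTf, −78 °C
Reagents that add atoms: tert-butyl hydroperoxide, CC(C)(C)OO; triisopropylsilyl trifluoromethanesulfonate, CC(C)[Si](OS(=O)(=O)C(F)(F)F)(C(C)C)C(C)C
Why: Electrophilic oxygenation of the lithium acetylide by lithium tert-butyl peroxide gives the ynolate, which the hindered silyl triflate traps on oxygen, and the kinetically fast sp C–H deprotonation followed by the anionic charge next to C3 should shield the C3–H from the bases present.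

Step 12
Reactants: 19 3-ethoxycyclobut-2-en-1-one
Product: 20 3-methoxycyclobut-2-en-1-one
Conditions: MeOH (solvent), p-TsOH (cat.), rt; then NaHCO3
Reagents that add atoms: methanol, CO
Why: Acid-catalysed addition–elimination at the β-carbon of the vinylogous ester exchanges the alkoxy group, driven by the large excess of methanol.

Step 13
Reactants: 18 triisopropylsilyl (3S,4E,7R)-7-(tert-butyldimethylsilyloxy)-3,9-bis[4-(triisopropylsilyloxy)phenyl]non-4-en-1-yn-1-yl ether; 20 3-methoxycyclobut-2-en-1-one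
Product: 25 2-Hep-5-methoxy-3-(triisopropylsilyloxy)phenol, via vinylketene 21 (not isolated), via vinylcyclobutenone 22 (not isolated), via dienylketene 23 (not isolated), via cyclohexadienone 24 (not isolated)
Conditions: 20 (1.5 equiv, added over 2 h), toluene, 80 → 110 °C, argon
Reagents that add atoms: none
Why: Thermal four-electron opening of 20 gives vinylketene 21, whose carbonyl carbon is attacked by the alkyne carbon bearing C7 (made nucleophilic by the siloxy oxygen), so the [2+2] adduct 22 has C7 next to the carbonyl and the siloxy carbon next to the carbon carrying the methoxyvinyl group. Four-electron opening of 22 gives dienylketene 23, and six-electron electrocyclisation between the ketene carbon and the terminal CH2 closes ring A as dienone 24, which tautomerises to phenol 25, so that C1'–C2', C2'–C3' and C4'–C5' are formed in one operation. This is the Danheiser benzannulation of a cyclobutenone with a siloxyalkyne, known to give resorcinol monosilyl ethers. No stereocentre is created, and C7 should pass through unchanged because the medium is neutral and aprotic and no intermediate places charge on C7. The one selectivity needed is the orientation of the ketene–alkyne addition, which the polarisation of the O-silyl ynol ether secures; it places OMe para to C7 and the free OH and the OTIPS group on either side of it, already differentiated.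

Step 14
Reactants: 25 2-Hep-5-methoxy-3-(triisopropylsilyloxy)phenol
Product: 26 [2-Hep-5-methoxy-3-(methoxymethoxy)phenoxy]triisopropylsilane
Conditions: MOMCl, i-Pr2NEt, DMAP (cat.), CH2Cl2, 0 °C → rt
Reagents that add atoms: chloromethyl methyl ether, COCCl
Why: Williamson-type acetal formation caps the phenol with a small chelating group that cannot migrate to an ortho carbanion as a silyl group would and that stops the phenol from adding to the chain alkene during iodination.

Step 15
Reactants: 26 [2-Hep-5-methoxy-3-(methoxymethoxy)phenoxy]triisopropylsilane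
Product: 27 [2-Hep-4-iodo-5-methoxy-3-(methoxymethoxy)phenoxy]triisopropylsilane
Conditions: NIS (1.05 equiv), MeCN, 0 °C, dark
Reagents that add atoms: N-iodosuccinimide, O=C1CCC(=O)N1I
Why: Electrophilic aromatic iodination should occur only on the trioxygenated ring A and preferentially at the position between OMOM and OMe, away from the bulky OTIPS group, and the other free position would lead to the same final compound.

Step 16
Reactants: 2 methyl (E)-3-[4-(triisopropylsilyloxy)phenyl]prop-2-enoate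
Product: 28 (E)-N-methoxy-N-methyl-3-[4-(triisopropylsilyloxy)phenyl]prop-2-enamide
Conditions: MeNHOMe·HCl, i-PrMgCl, THF, −20 °C
Reagents that add atoms: N,O-dimethylhydroxylamine hydrochloride, CNOC.Cl
Why: Aminolysis of the ester by the chloromagnesium amide formed in situ gives the Weinreb amide, the Grignard reagent being consumed by the N–H acid faster than it can add to the enoate.

Step 17
Reactants: 27 [2-Hep-4-iodo-5-methoxy-3-(methoxymethoxy)phenoxy]triisopropylsilane; 28 (E)-N-methoxy-N-methyl-3-[4-(triisopropylsilyloxy)phenyl]prop-2-enamide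
Product: 31 (E)-1-[3-Hep-6-methoxy-2-(methoxymethoxy)-4-(triisopropylsilyloxy)phenyl]-3-[4-(triisopropylsilyloxy)phenyl]prop-2-en-1-one, via aryllithium 29 (not isolated), via lithium hemiaminal 30 (not isolated)
Conditions: n-BuLi (1.05 equiv), THF, −78 °C, 5 min; then 28, −78 → −40 °C; AcOH, −78 °C
Reagents that add atoms: none
Why: Iodine–lithium exchange is faster than deprotonation at C7, the aryllithium is held by the ortho OMOM and OMe groups, and its 1,2-addition to the Weinreb amide gives a chelated tetrahedral intermediate that releases the enone only on the cold acidic quench.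

Step 18
Reactants: 31 (E)-1-[3-Hep-6-methoxy-2-(methoxymethoxy)-4-(triisopropylsilyloxy)phenyl]-3-[4-(triisopropylsilyloxy)phenyl]prop-2-en-1-one
Product: 32 (E)-1-{2-hydroxy-3-[(1S,2E,5R)-5-hydroxy-1,7-bis[4-(triisopropylsilyloxy)phenyl]hept-2-en-1-yl]-6-methoxy-4-(triisopropylsilyloxy)phenyl}-3-[4-(triisopropylsilyloxy)phenyl]prop-2-en-1-one
Conditions: HCl (0.2 M, from AcCl), MeOH–THF, 0 °C → rt
Reagents that add atoms: none
Why: Dilute acid methanolysis should remove the MOM group, which is activated by the ortho carbonyl, and the secondary TBS ether, while aryl TIPS ethers resist acid and the acyl group keeps ring A from being protonated at C3'.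

Step 19
Reactants: 32 (E)-1-{2-hydroxy-3-[(1S,2E,5R)-5-hydroxy-1,7-bis[4-(triisopropylsilyloxy)phenyl]hept-2-en-1-yl]-6-methoxy-4-(triisopropylsilyloxy)phenyl}-3-[4-(triisopropylsilyloxy)phenyl]prop-2-en-1-one
Product: 33 (E)-1-{2,4-dihydroxy-3-[(1S,2E,5R)-5-hydroxy-1,7-bis(4-hydroxyphenyl)hept-2-en-1-yl]-6-methoxyphenyl}-3-(4-hydroxyphenyl)prop-2-en-1-one
Conditions: Bu4NF, AcOH (1:1, 5 equiv each), THF, 0 °C → rt
Reagents that add atoms: none
Why: Fluoride cleaves the four aryl silyl ethers quickly, and the acetic acid buffer keeps the phenols protonated so that neither cyclisation of the 2'-hydroxy enone to a flavanone nor ionisation at C7 should compete.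

**Compound list**

1 | methyl (E)-3-(4-hydroxyphenyl)prop-2-enoate | COC(=O)/C=C/c1ccc(O)cc1 | starting material
2 | methyl (E)-3-[4-(triisopropylsilyloxy)phenyl]prop-2-enoate | COC(=O)/C=C/c1ccc(O[Si](C(C)C)(C(C)C)C(C)C)cc1 | intermediate
3 | (E)-3-[4-(triisopropylsilyloxy)phenyl]prop-2-en-1-ol | OC/C=C/c1ccc(O[Si](C(C)C)(C(C)C)C(C)C)cc1 | intermediate
4 | diethyl (E)-3-[4-(triisopropylsilyloxy)phenyl]prop-2-en-1-yl phosphate | CCOP(=O)(OCC)OC/C=C/c1ccc(O[Si](C(C)C)(C(C)C)C(C)C)cc1 | intermediate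
5 | ethynyltrimethylsilane | C#C[Si](C)(C)C | starting material
6 | diisobutyl[(trimethylsilyl)ethynyl]aluminium (formed in the flask) | CC(C)C[Al](CC(C)C)C#C[Si](C)(C)C | intermediate
7 | (S)-trimethyl{3-[4-(triisopropylsilyloxy)phenyl]pent-4-en-1-yn-1-yl}silane | C[Si](C)(C)C#C[C@@H](C=C)c1ccc(O[Si](C(C)C)(C(C)C)C(C)C)cc1 | intermediate
8 | 3-(4-hydroxyphenyl)propan-1-ol | OCCCc1ccc(O)cc1 | starting material
9 | 3-[4-(triisopropylsilyloxy)phenyl]propan-1-ol | OCCCc1ccc(O[Si](C(C)C)(C(C)C)C(C)C)cc1 | intermediate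
10 | 3-[4-(triisopropylsilyloxy)phenyl]propanal | O=CCCc1ccc(O[Si](C(C)C)(C(C)C)C(C)C)cc1 | intermediate
11 | (R)-1-[4-(triisopropylsilyloxy)phenyl]hex-5-en-3-yl diisopinocampheylborinate (formed in the flask) | C=CC[C@H](OB([C@@H]1C[C@@H]2C[C@H]([C@H]1C)C2(C)C)[C@@H]1C[C@@H]2C[C@H]([C@H]1C)C2(C)C)CCc1ccc(O[Si](C(C)C)(C(C)C)C(C)C)cc1 | intermediate
12 | (R)-1-[4-(triisopropylsilyloxy)phenyl]hex-5-en-3-ol | C=CC[C@H](O)CCc1ccc(O[Si](C(C)C)(C(C)C)C(C)C)cc1 | intermediate
13 | (R)-tert-butyldimethyl({1-[4-(triisopropylsilyloxy)phenyl]hex-5-en-3-yl}oxy)silane | C=CC[C@H](O[Si](C)(C)C(C)(C)C)CCc1ccc(O[Si](C(C)C)(C(C)C)C(C)C)cc1 | intermediate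
14 | (3S,4E,7R)-7-(tert-butyldimethylsilyloxy)-3,9-bis[4-(triisopropylsilyloxy)phenyl]-1-(trimethylsilyl)non-4-en-1-yne | C[Si](C)(C)C#C[C@@H](/C=C/C[C@H](O[Si](C)(C)C(C)(C)C)CCc1ccc(O[Si](C(C)C)(C(C)C)C(C)C)cc1)c1ccc(O[Si](C(C)C)(C(C)C)C(C)C)cc1 | intermediate
15 | (3R,4E,7R)-7-(tert-butyldimethylsilyloxy)-3,9-bis[4-(triisopropylsilyloxy)phenyl]non-4-en-1-yne | C#C[C@@H](/C=C/C[C@H](O[Si](C)(C)C(C)(C)C)CCc1ccc(O[Si](C(C)C)(C(C)C)C(C)C)cc1)c1ccc(O[Si](C(C)C)(C(C)C)C(C)C)cc1 | intermediate
16 | lithium acetylide of 15 (lithium on C1; formed in the flask) | [Li]C#C[C@@H](/C=C/C[C@H](O[Si](C)(C)C(C)(C)C)CCc1ccc(O[Si](C(C)C)(C(C)C)C(C)C)cc1)c1ccc(O[Si](C(C)C)(C(C)C)C(C)C)cc1 | intermediate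
17 | lithium (3S,4E,7R)-7-(tert-butyldimethylsilyloxy)-3,9-bis[4-(triisopropylsilyloxy)phenyl]non-4-en-1-yn-1-olate (formed in the flask) | [Li]OC#C[C@@H](/C=C/C[C@H](O[Si](C)(C)C(C)(C)C)CCc1ccc(O[Si](C(C)C)(C(C)C)C(C)C)cc1)c1ccc(O[Si](C(C)C)(C(C)C)C(C)C)cc1 | intermediate
18 | triisopropylsilyl (3S,4E,7R)-7-(tert-butyldimethylsilyloxy)-3,9-bis[4-(triisopropylsilyloxy)phenyl]non-4-en-1-yn-1-yl ether | CC(C)[Si](OC#C[C@@H](/C=C/C[C@H](O[Si](C)(C)C(C)(C)C)CCc1ccc(O[Si](C(C)C)(C(C)C)C(C)C)cc1)c1ccc(O[Si](C(C)C)(C(C)C)C(C)C)cc1)(C(C)C)C(C)C | intermediate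
19 | 3-ethoxycyclobut-2-en-1-one | CCOC1=CC(=O)C1 | starting material
20 | 3-methoxycyclobut-2-en-1-one | COC1=CC(=O)C1 | intermediate
21 | 3-methoxybuta-1,3-dien-1-one (vinylketene; formed in the flask) | C=C(OC)C=C=O | intermediate
22 | 2-Hep-4-(1-methoxyethenyl)-3-(triisopropylsilyloxy)cyclobut-2-en-1-one (either configuration at ring C4; formed in the flask) | O=C1C([C@@H](/C=C/C[C@H](O[Si](C)(C)C(C)(C)C)CCc2ccc(O[Si](C(C)C)(C(C)C)C(C)C)cc2)c2ccc(O[Si](C(C)C)(C(C)C)C(C)C)cc2)=C(O[Si](C(C)C)(C(C)C)C(C)C)C1C(=C)OC | intermediate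
23 | (3E)-2-Hep-5-methoxy-3-(triisopropylsilyloxy)hexa-1,3,5-trien-1-one (dienylketene; formed in the flask) | O=C=C([C@@H](/C=C/C[C@H](O[Si](C)(C)C(C)(C)C)CCc1ccc(O[Si](C(C)C)(C(C)C)C(C)C)cc1)c1ccc(O[Si](C(C)C)(C(C)C)C(C)C)cc1)/C(O[Si](C(C)C)(C(C)C)C(C)C)=C\C(=C)OC | intermediate
24 | 2-Hep-5-methoxy-3-(triisopropylsilyloxy)cyclohexa-2,4-dien-1-one (formed in the flask) | O=C1CC(OC)=CC(O[Si](C(C)C)(C(C)C)C(C)C)=C1[C@@H](/C=C/C[C@H](O[Si](C)(C)C(C)(C)C)CCc2ccc(O[Si](C(C)C)(C(C)C)C(C)C)cc2)c2ccc(O[Si](C(C)C)(C(C)C)C(C)C)cc2 | intermediate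
25 | 2-{(1S,2E,5R)-5-(tert-butyldimethylsilyloxy)-1,7-bis[4-(triisopropylsilyloxy)phenyl]hept-2-en-1-yl}-5-methoxy-3-(triisopropylsilyloxy)phenol | COc1cc(O)c([C@@H](/C=C/C[C@H](O[Si](C)(C)C(C)(C)C)CCc2ccc(O[Si](C(C)C)(C(C)C)C(C)C)cc2)c2ccc(O[Si](C(C)C)(C(C)C)C(C)C)cc2)c(O[Si](C(C)C)(C(C)C)C(C)C)c1 | intermediate
26 | [2-Hep-5-methoxy-3-(methoxymethoxy)phenoxy]triisopropylsilane | COc1cc(OCOC)c([C@@H](/C=C/C[C@H](O[Si](C)(C)C(C)(C)C)CCc2ccc(O[Si](C(C)C)(C(C)C)C(C)C)cc2)c2ccc(O[Si](C(C)C)(C(C)C)C(C)C)cc2)c(O[Si](C(C)C)(C(C)C)C(C)C)c1 | intermediate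
27 | [2-Hep-4-iodo-5-methoxy-3-(methoxymethoxy)phenoxy]triisopropylsilane | COc1cc(O[Si](C(C)C)(C(C)C)C(C)C)c([C@@H](/C=C/C[C@H](O[Si](C)(C)C(C)(C)C)CCc2ccc(O[Si](C(C)C)(C(C)C)C(C)C)cc2)c2ccc(O[Si](C(C)C)(C(C)C)C(C)C)cc2)c(OCOC)c1I | intermediate
28 | (E)-N-methoxy-N-methyl-3-[4-(triisopropylsilyloxy)phenyl]prop-2-enamide | CON(C)C(=O)/C=C/c1ccc(O[Si](C(C)C)(C(C)C)C(C)C)cc1 | intermediate
29 | aryllithium from 27 (lithium in place of iodine; formed in the flask) | COc1cc(O[Si](C(C)C)(C(C)C)C(C)C)c([C@@H](/C=C/C[C@H](O[Si](C)(C)C(C)(C)C)CCc2ccc(O[Si](C(C)C)(C(C)C)C(C)C)cc2)c2ccc(O[Si](C(C)C)(C(C)C)C(C)C)cc2)c(OCOC)c1[Li] | intermediate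
30 | lithium alkoxide of the N-methoxy-N-methyl hemiaminal from 29 and 28 (either configuration at the new carbon; formed in the flask) | COc1cc(O[Si](C(C)C)(C(C)C)C(C)C)c([C@@H](/C=C/C[C@H](O[Si](C)(C)C(C)(C)C)CCc2ccc(O[Si](C(C)C)(C(C)C)C(C)C)cc2)c2ccc(O[Si](C(C)C)(C(C)C)C(C)C)cc2)c(OCOC)c1C(O[Li])(N(C)OC)/C=C/c1ccc(O[Si](C(C)C)(C(C)C)C(C)C)cc1 | intermediate
31 | (E)-1-[3-Hep-6-methoxy-2-(methoxymethoxy)-4-(triisopropylsilyloxy)phenyl]-3-[4-(triisopropylsilyloxy)phenyl]prop-2-en-1-one | COc1cc(O[Si](C(C)C)(C(C)C)C(C)C)c([C@@H](/C=C/C[C@H](O[Si](C)(C)C(C)(C)C)CCc2ccc(O[Si](C(C)C)(C(C)C)C(C)C)cc2)c2ccc(O[Si](C(C)C)(C(C)C)C(C)C)cc2)c(OCOC)c1C(=O)/C=C/c1ccc(O[Si](C(C)C)(C(C)C)C(C)C)cc1 | intermediate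
32 | (E)-1-{2-hydroxy-3-[(1S,2E,5R)-5-hydroxy-1,7-bis[4-(triisopropylsilyloxy)phenyl]hept-2-en-1-yl]-6-methoxy-4-(triisopropylsilyloxy)phenyl}-3-[4-(triisopropylsilyloxy)phenyl]prop-2-en-1-one | COc1cc(O[Si](C(C)C)(C(C)C)C(C)C)c([C@@H](/C=C/C[C@H](O)CCc2ccc(O[Si](C(C)C)(C(C)C)C(C)C)cc2)c2ccc(O[Si](C(C)C)(C(C)C)C(C)C)cc2)c(O)c1C(=O)/C=C/c1ccc(O[Si](C(C)C)(C(C)C)C(C)C)cc1 | intermediate
33 | (E)-1-{2,4-dihydroxy-3-[(1S,2E,5R)-5-hydroxy-1,7-bis(4-hydroxyphenyl)hept-2-en-1-yl]-6-methoxyphenyl}-3-(4-hydroxyphenyl)prop-2-en-1-one | COc1cc(O)c([C@@H](/C=C/C[C@H](O)CCc2ccc(O)cc2)c2ccc(O)cc2)c(O)c1C(=O)/C=C/c1ccc(O)cc1 | target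

**Step count and risks**

Total steps: 19. Longest linear sequence: 13 steps (1 → 2 → 3 → 4 → 7 → 14 → 15 → 18 → 25 → 26 → 27 → 31 → 32 → 33; the branch from 8 is equally long).

Risk at step 13. The alkoxy-stabilised cyclobutenone 20 may open to the vinylketene only at temperatures at which the siloxyalkyne undergoes a 1,3-silyl shift to a C-silyl ketene, C7 loses its configuration, or the product phenol is acylated by excess ketene. The fallback generates the same vinylketene 21 at room temperature by photochemical Wolff rearrangement and sets out from 18. 3-Methoxybut-3-en-2-one F1 is trifluoroacetylated at its methyl group (LiN(SiMe3)2, CF3CO2CH2CF3, THF, −78 °C) to 1,1,1-trifluoro-5-methoxyhex-5-ene-2,4-dione F2. Detrifluoroacetylative diazo transfer (MsN3, Et3N, H2O, MeCN) converts this into 1-diazo-3-methoxybut-3-en-2-one F3. Irradiation of this diazo ketone with 18 in ClCH2CH2Cl at room temperature, then brief warming to 80 °C, should run the same cascade through 22, 23 and 24 and return to the route at 25.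

Risk at step 11. Proton transfer from the triply activated C3–H to acetylide, amide or tert-butoxide during the hours at 0 °C would give allene or conjugated enyne isomers and erase C7. The fallback sets out from 14 and carries ring C through the basic stage as its phenoxide, which strongly lowers the acidity of the benzylic C–H. Bu4NF (THF, 0 °C) removes the two aryl TIPS groups and the C-silyl group but not the secondary TBS ether, giving (3R,4E,7R)-7-(tert-butyldimethylsilyloxy)-3,9-bis(4-hydroxyphenyl)non-4-en-1-yne F4. In one flask this is treated with n-BuLi (3 equiv, −78 °C), oxidised with LiOOt-Bu as before, and silylated with TIPSOTf (3.5 equiv) on the ynolate and on both phenoxides, returning to the route at 18.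

Risk at step 17. Acyl transfer from the Weinreb amide to the doubly flanked aryllithium may be slow, leaving time for proton transfer from C7–H to the aryllithium or for conjugate addition. The fallback sets out from 3 and 27 and uses a far more electrophilic partner. MnO2 (CH2Cl2, rt) oxidises 3 to (E)-3-[4-(triisopropylsilyloxy)phenyl]prop-2-enal F5. The aryllithium 29 from 27 should add to this aldehyde within minutes at −78 °C to give (E)-1-[3-Hep-6-methoxy-2-(methoxymethoxy)-4-(triisopropylsilyloxy)phenyl]-3-[4-(triisopropylsilyloxy)phenyl]prop-2-en-1-ol F6 as a mixture at the carbinol carbon. MnO2 oxidation of this doubly activated alcohol returns to the route at 31.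

**Further compounds**

F1 | step 13 | 3-methoxybut-3-en-2-one | CC(=O)C(=C)OC
F2 | step 13 | 1,1,1-trifluoro-5-methoxyhex-5-ene-2,4-dione | C=C(OC)C(=O)CC(=O)C(F)(F)F
F3 | step 13 | 1-diazo-3-methoxybut-3-en-2-one | C=C(OC)C(=O)C=[N+]=[N-]
F4 | step 11 | (3R,4E,7R)-7-(tert-butyldimethylsilyloxy)-3,9-bis(4-hydroxyphenyl)non-4-en-1-yne | C#C[C@@H](/C=C/C[C@H](O[Si](C)(C)C(C)(C)C)CCc1ccc(O)cc1)c1ccc(O)cc1
F5 | step 17 | (E)-3-[4-(triisopropylsilyloxy)phenyl]prop-2-enal | O=C/C=C/c1ccc(O[Si](C(C)C)(C(C)C)C(C)C)cc1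
F6 | step 17 | (E)-1-[3-Hep-6-methoxy-2-(methoxymethoxy)-4-(triisopropylsilyloxy)phenyl]-3-[4-(triisopropylsilyloxy)phenyl]prop-2-en-1-ol | COc1cc(O[Si](C(C)C)(C(C)C)C(C)C)c([C@@H](/C=C/C[C@H](O[Si](C)(C)C(C)(C)C)CCc2ccc(O[Si](C(C)C)(C(C)C)C(C)C)cc2)c2ccc(O[Si](C(C)C)(C(C)C)C(C)C)cc2)c(OCOC)c1C(O)/C=C/c1ccc(O[Si](C(C)C)(C(C)C)C(C)C)cc1
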